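## Retrosynthetic overview

1. Feature: in the ten-membered carbocycle, the run C3(=O)–C4(Me)=C5–C6–C7(C11,C12,C13)–C8 is the six-membered ring of carvone with its C3–C8 bond missing. C2, C1, C10 and C9 fill the gap, and Z-C4=C5 is the ring alkene of the terpene.
2. Late disconnections: γ-lactone C12–O6 (oxidative lactonisation, last ring), isopropenyl C12–H oxidation, C1–C2 oxirane (nucleophilic epoxidation of the E-enone), C8 isobutyrate, C8–OH (C10–OH-directed C8=C9 epoxidation, then hydride at C9), C1=C2 (Saegusa–Ito).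
3. Key disconnection: C1–C10. The retro-[3,3] shift re-forms C3–C8 and contracts the ten-membered ring to a 3-vinyl-8-alkenylcyclohexenol. Its alkenyl terminus is an E enol ether that carries both the C10 methyl and the C10 oxygen.
4. The cyclohexenol comes from (S)-carvone. C6–O is set first, by γ-hydroxylation in the six-membered ring, where C4=C5 cannot isomerise. C8 propargylation, C3 vinylation, alkyne shift on the silyl-masked carbinol, hydrostannation–iodination and Cu-catalysed etherification follow.
5. Ring order: six-membered carbocycle (chiral pool) → ten-membered carbocycle (step 10) → transient C8–C9 oxirane → C1–C2 oxirane → γ-lactone.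

Key step: step 10

Remark: the atom labels C1–C15 of the target are used for all intermediates (epoxide C1–C2, ketone C3, C4(Me)=C5, lactone O on C6, C7, ester O on C8, C9, C10(Me)OH, C11=C13, C12 lactone carbonyl).

Assumption: the two C3 carbinols that occur between steps 14 and 16 are carried as C3-epimer mixtures, because C3 returns to the ketone.

## Route

Step 1
Reactants: 1 (S)-(+)-carvone
Product: 3 (4R,5S)-4-hydroxycarvone (C6–OH trans to the isopropenyl group), via γ-hydroperoxide 2 (not isolated)
Conditions: KOt-Bu (1.2 equiv), O2 (1 atm), P(OEt)3, Cu–Al mixed oxide (cat.), THF/t-BuOH, 0 °C; AcOH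
Reagents that add atoms: dioxygen, O=O
Why: Vinylogous (γ) aerobic hydroxylation of an enone, in which the thermodynamic extended dienolate O–C3=C4–C5=C6 takes up O2 at C6 on the face anti to the neighbouring C7 isopropenyl group (6,7-trans), the phosphite reduces the hydroperoxide, and the six-membered ring holds C4=C5 cis, which a later oxidation in the ten-membered ring could not guarantee.

Step 2
Reactants: 3 (4R,5S)-4-hydroxycarvone
Product: 4 (4R,5S)-4-(triisopropylsilyloxy)carvone
Conditions: TIPSOTf, 2,6-lutidine, CH2Cl2, 0 °C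
Reagents that add atoms: triisopropylsilyl triflate, CC(C)[Si](C(C)C)(C(C)C)OS(=O)(=O)C(F)(F)F
Why: Silyl ether formation with a silyl triflate, the bulky TIPS group being chosen to outlast a later fluoride cleavage of a TES ether and to resist O-to-O silyl migration when the C3 alkoxide is generated.

Step 3
Reactants: 4 (4R,5S)-4-(triisopropylsilyloxy)carvone; 5 propargyl bromide
Product: 7 (4R,5S,6R)-6-(prop-2-ynyl)-4-(triisopropylsilyloxy)carvone, via lithium dienolate 6 (not isolated)
Conditions: LDA (1.1 equiv), THF, −78 °C; 5, DMPU, −78 → −30 °C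
Reagents that add atoms: propargyl bromide (5), C#CCBr
Why: Kinetic α′-deprotonation and SN2 alkylation of the cross-conjugated lithium dienolate, the bromide approaching C8 anti to the adjacent isopropenyl group to give the 7,8-trans (diequatorial) ketone, which is also the thermodynamic epimer.

Step 4
Reactants: 7 (4R,5S,6R)-6-(prop-2-ynyl)-4-(triisopropylsilyloxy)carvone; 8 vinylmagnesium bromide
Product: 9 (1R,4R,5S,6R)-1-ethenyl-2-methyl-5-(prop-1-en-2-yl)-6-(prop-2-ynyl)-4-(triisopropylsilyloxy)cyclohex-2-en-1-ol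
Conditions: 8 (3 equiv; one is consumed by the alkyne C–H), LaCl3·2LiCl, THF, −20 °C; H2O
Reagents that add atoms: vinylmagnesium bromide (8), C=C[Mg]Br
Why: Lanthanide-assisted Grignard 1,2-addition in which the bulky reagent attacks equatorially, on the carbonyl face away from the C8 side chain as with 2-alkylcyclohexanones, so that the vinyl group ends trans to the propargyl group and the hydroxyl axial (3R), the C3 epimer being removed by chromatography.

Step 5
Reactants: 9 tertiary vinyl carbinol
Product: 10 triethylsilyl ether of 9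
Conditions: TESOTf, 2,6-lutidine, CH2Cl2, −78 → 0 °C
Reagents that add atoms: triethylsilyl triflate, CC[Si](CC)(CC)OS(=O)(=O)C(F)(F)F
Why: Silylation of the tertiary alcohol with a silyl triflate, needed because a free potassium alkoxide under the next conditions would start a premature [3,3] shift through the allene or alkyne.

Step 6
Reactants: 10 triethylsilyl ether with prop-2-ynyl side chain
Product: 11 (1R,4R,5S,6S) prop-1-ynyl isomer of 10
Conditions: KOt-Bu (30 mol %), DMSO/THF, rt
Reagents that add atoms: none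
Why: Base-catalysed prototropic alkyne isomerisation (propargyl → allene → prop-1-ynyl) to the more stable internal alkyne, which places C9 and C10 directly on C8 and leaves the far less acidic C8–H and C7–H stereocentres untouched.

Step 7
Reactants: 11 prop-1-ynyl silyl ether
Product: 13 (E)-2-iodoprop-1-enyl compound (CH3 cis to C8), via alkenylstannane 12 (not isolated)
Conditions: Bu3SnH (1.3 equiv), PdCl2(PPh3)2 (3 mol %), THF, 0 °C → rt; then I2, NaHCO3, CH2Cl2, 0 °C
Reagents that add atoms: iodine, II
Why: Pd-catalysed syn-hydrostannation, which engages the alkyne but not the vinyl or isopropenyl groups and puts tin on the less hindered, methyl-bearing C10, followed by iododestannylation with retention, so that the methyl group is fixed cis to C8.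

Step 8
Reactants: 13 (E)-alkenyl iodide; 14 4-methoxybenzyl alcohol
Product: 15 TES-protected (E)-2-(4-methoxybenzyloxy)prop-1-enyl compound
Conditions: 14 (2 equiv), CuI (10 mol %), 3,4,7,8-tetramethyl-1,10-phenanthroline (20 mol %), Cs2CO3, toluene, 90 °C
Reagents that add atoms: 4-methoxybenzyl alcohol (14), COc1ccc(CO)cc1
Why: Ullmann-type copper-catalysed C–O coupling of an alkenyl iodide with an alcohol, which proceeds with retention of the alkene geometry and so delivers the E enol ether, the silyl-masked 1,5-diene being thermally inert at this temperature.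

Step 9
Reactants: 15 TES-protected enol ether
Product: 16 (1R,4R,5S,6S)-1-ethenyl-6-[(1E)-2-(4-methoxybenzyloxy)prop-1-enyl]-2-methyl-5-(prop-1-en-2-yl)-4-(triisopropylsilyloxy)cyclohex-2-en-1-ol
Conditions: TBAF (1.2 equiv), THF, 0 °C
Reagents that add atoms: none
Why: Fluoride desilylation in which the TES ether is cleaved far faster than the hindered TIPS ether, while the basic medium spares the acid-labile enol ether.

Step 10
Reactants: 16 3-vinyl-8-alkenylcyclohexenol
Product: 19 (4Z,8E)-10-(4-methoxybenzyloxy)-4,10-dimethyl-7-(prop-1-en-2-yl)-6-(triisopropylsilyloxy)cyclodeca-4,8-dien-3-one (6R,7S,10S; target numbering), via potassium alkoxide 17 (not isolated), via potassium enolate 18 (not isolated)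
Conditions: KH (1.5 equiv), 18-crown-6 (1.5 equiv), THF, 0 °C → rt; AcOH, −78 °C
Reagents that add atoms: none
Why: KH with 18-crown-6 gives the ion-separated potassium alkoxide 17, whose oxyanion weakens the adjacent C3–C8 bond and drives a concerted, suprafacial [3,3] shift of the hexadiene C1=C2–C3–C8–C9=C10 at or near room temperature. The closest known reaction type is the anionic oxy-Cope ring expansion of trans-1,2-dialkenylcyclohexanols to (E)-cyclodec-5-enones. The ten-membered ring is closed not end to end but by four-atom ring enlargement: C1–C10 forms while C3–C8 breaks in a chair-like six-centre array fused to the cyclohexene like a trans-decalin, with the ring bonds C3–C4 and C8–C7 equatorial and the C–O− bond axial. C10 is the only new stereocentre and is controlled by C8 (itself set from C7 of carvone): C1 can reach C9=C10 only on the face syn to the breaking C3–C8 bond, and A1,3 strain between the C10 methyl (cis to C8) and C7 allows only the C8–C9 rotamer with H8 inside, so the methyl becomes axial and the OPMB equatorial in the array, C8=C9 emerges E and C10 has the configuration of the target. The step needs [3,3] to win over [1,3] shift, fragmentation and silyl migration, which the diequatorial trans-dialkenyl geometry, the bulky TIPS group and the irreversible formation of the cross-conjugated enolate 18 should secure, and C4=C5 lies outside the array and is carried over as the Z-enone. Protonation at low temperature gives 19.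

Step 11
Reactants: 19 cyclodecadienone
Product: 21 (1E,4Z,8E)-cyclodeca-1,4,8-trien-3-one with 10-OPMB, 6-OTIPS and 7-isopropenyl (6R,7S,10R), via trimethylsilyl enol ether 20 (not isolated)
Conditions: LiHMDS, TMSCl, THF, −78 °C; then Pd(OAc)2 (1.1 equiv), MeCN, rt
Reagents that add atoms: none
Why: Kinetic enolisation can only take place at C2 because C4 is sp2, and Saegusa–Ito oxidation of the silyl enol ether by syn β-hydride elimination from the rotamer with C3 and the quaternary C10 anti gives the E-enone, whose geometry also keeps the future C10 hydroxyl from adding to C3=O.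

Step 12
Reactants: 21 trienone PMB ether
Product: 22 (1E,4Z,8E)-10-hydroxy trienone (6R,7S,10R)
Conditions: DDQ (1.3 equiv), CH2Cl2/pH 7 buffer, 0 °C
Reagents that add atoms: none
Why: Oxidative PMB cleavage (benzylic hydride abstraction by DDQ, then hydrolysis of the oxocarbenium ion), which leaves the silyl ether and alkenes alone and does not touch the C10–O bond.

Step 13
Reactants: 22 10-hydroxy trienone
Product: 23 8,9-epoxy-10-hydroxy dienone (6R,7R,8S,9R,10S)
Conditions: VO(acac)2 (5 mol %), t-BuOOH (decane), CH2Cl2, 0 °C → rt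
Reagents that add atoms: tert-butyl hydroperoxide, CC(C)(C)OO
Why: Vanadium-catalysed hydroxyl-directed epoxidation, in which only the unconjugated C8=C9 of the two alkenes allylic to C10–OH is nucleophilic enough, and, because the vanadate ester needs a small O–C10–C9=C8 dihedral angle while the ring bond C10–C1 stands roughly perpendicular on the opposite face, oxygen is delivered anti to O-10 in the zig-zag sense (erythro), which is the C8–O configuration of the target.

Step 14
Reactants: 23 epoxy dienone
Product: 24 8,9-epoxy-1,4-diene-3,10-diol (C3 epimers)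
Conditions: NaBH4, CeCl3·7H2O, MeOH, −78 → −20 °C
Reagents that add atoms: none
Why: Luche reduction, a clean 1,2-reduction that takes the cross-conjugated dienone out of play before the aluminium hydride step, the new C3 centre being erased again in step 16.

Step 15
Reactants: 24 epoxy diol
Product: 25 1,4-diene-3,8,10-triol (6R,7R,8R,10R; C3 epimers)
Conditions: Red-Al (5 equiv), THF, 0 °C → rt; Rochelle salt
Reagents that add atoms: none
Why: Red-Al reduction of a 2,3-epoxy alcohol, in which the aluminate bound to O-10 delivers hydride intramolecularly to C9 from the side opposite the oxirane oxygen to give the 1,3-diol, leaving the C8–O bond and its configuration untouched.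

Step 16
Reactants: 25 triol
Product: 26 8,10-dihydroxy-(1E,4Z)-dien-3-one (6R,7R,8R,10R)
Conditions: MnO2 (excess), CH2Cl2, rt
Reagents that add atoms: none
Why: Chemoselective MnO2 oxidation, since only the doubly allylic C3 carbinol is activated while C8–OH is not allylic and C10–OH is tertiary.

Step 17
Reactants: 26 dihydroxy dienone; 27 isobutyric anhydride
Product: 28 8-isobutyrate of 26
Conditions: 27 (1.5 equiv), DMAP (cat.), Et3N, CH2Cl2, 0 °C → rt
Reagents that add atoms: isobutyric anhydride (27), CC(C)C(=O)OC(=O)C(C)C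
Why: DMAP-catalysed acylation that esterifies the secondary C8–OH with retention and leaves the tertiary C10–OH free.

Step 18
Reactants: 28 dienone isobutyrate
Product: 29 (1R,2R)-1,2-epoxy-3-ketone (1R,2R,6R,7R,8R,10R)
Conditions: t-BuOOH (decane), DBU, CH2Cl2, 0 °C → rt
Reagents that add atoms: tert-butyl hydroperoxide, CC(C)(C)OO
Why: Weitz–Scheffer nucleophilic epoxidation, in which t-BuOO− adds to C1 of the less substituted E-enone rather than to C5 of the α-methylated Z-enone or to the unactivated isopropenyl group, the free C10–OH hydrogen-bonds the peroxide and, with the ring bond C10–C9 covering the other face, guides it to the hydroxyl-bearing face (oxirane O syn to O-10), and closure of the enolate gives the trans-oxirane.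

Step 19
Reactants: 29 epoxy ketone
Product: 30 12-hydroxy compound (isopropenyl CH3 → CH2OH)
Conditions: SeO2 (0.3 equiv), t-BuOOH, CH2Cl2, 0 °C → rt
Reagents that add atoms: tert-butyl hydroperoxide, CC(C)(C)OO; selenium dioxide (oxygen relay), O=[Se]=O
Why: Selenium dioxide allylic oxidation (ene reaction, then [2,3] shift) at the only electron-rich alkene left, directed to the methyl group because C7–H is shielded and deactivated by the two oxygenated neighbours, and any over-oxidised enal converges in step 21.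

Step 20
Reactants: 30 TIPS-protected allylic alcohol
Product: 31 6,12-diol
Conditions: HF·pyridine, pyridine, THF, 0 °C → rt
Reagents that add atoms: none
Why: Buffered fluoride cleavage of the silyl ether without base, so that ester migration and epoxide migration are avoided, and any reversible 3,6-hemiketal of the freed Z-γ-hydroxy enone drains into the lactone in the next step.

Step 21
Reactants: 31 6,12-diol
Product: 34 CNP0273626.1 (target), via hydroxy enal 32 (not isolated), via lactol 33 (not isolated)
Conditions: TEMPO (20 mol %), PhI(OAc)2 (2.5 equiv), CH2Cl2, rt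
Reagents that add atoms: none
Why: TEMPO/PhI(OAc)2 oxidative lactonisation of a 1,4-diol, in which the primary allylic alcohol is oxidised first, C6–OH closes the lactol and a second oxidation gives the trans-fused α-methylene-γ-butyrolactone without touching a stereocentre.

## Compound list

1 | (S)-(+)-carvone | CC1=CC[C@@H](CC1=O)C(C)=C | starting material
2 | (4R,5S)-4-hydroperoxycarvone | CC1=C[C@@H](OO)[C@@H](CC1=O)C(C)=C | intermediate
3 | (4R,5S)-4-hydroxycarvone | CC1=C[C@@H](O)[C@@H](CC1=O)C(C)=C | intermediate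
4 | (4R,5S)-4-(triisopropylsilyloxy)carvone | CC1=C[C@@H](O[Si](C(C)C)(C(C)C)C(C)C)[C@@H](CC1=O)C(C)=C | intermediate
5 | propargyl bromide | C#CCBr | starting material
6 | lithium cross-conjugated dienolate of 4 | CC1=C[C@@H](O[Si](C(C)C)(C(C)C)C(C)C)[C@@H](C=C1[O-])C(C)=C.[Li+] | intermediate
7 | (4R,5S,6R)-6-(prop-2-ynyl)-4-(triisopropylsilyloxy)carvone | CC1=C[C@@H](O[Si](C(C)C)(C(C)C)C(C)C)[C@H](C(C)=C)[C@@H](CC#C)C1=O | intermediate
8 | vinylmagnesium bromide | C=C[Mg]Br | starting material
9 | (1R,4R,5S,6R)-1-ethenyl-2-methyl-5-(prop-1-en-2-yl)-6-(prop-2-ynyl)-4-(triisopropylsilyloxy)cyclohex-2-en-1-ol | C=C[C@]1(O)C(C)=C[C@@H](O[Si](C(C)C)(C(C)C)C(C)C)[C@H](C(C)=C)[C@H]1CC#C | intermediate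
10 | triethylsilyl ether of 9 | C=C[C@]1(O[Si](CC)(CC)CC)C(C)=C[C@@H](O[Si](C(C)C)(C(C)C)C(C)C)[C@H](C(C)=C)[C@H]1CC#C | intermediate
11 | prop-1-ynyl isomer of 10 (1R,4R,5S,6S) | C=C[C@]1(O[Si](CC)(CC)CC)C(C)=C[C@@H](O[Si](C(C)C)(C(C)C)C(C)C)[C@H](C(C)=C)[C@H]1C#CC | intermediate
12 | (E)-2-(tributylstannyl)prop-1-enyl compound | C=C[C@]1(O[Si](CC)(CC)CC)C(C)=C[C@@H](O[Si](C(C)C)(C(C)C)C(C)C)[C@H](C(C)=C)[C@H]1/C=C(\C)[Sn](CCCC)(CCCC)CCCC | intermediate
13 | (E)-2-iodoprop-1-enyl compound | C=C[C@]1(O[Si](CC)(CC)CC)C(C)=C[C@@H](O[Si](C(C)C)(C(C)C)C(C)C)[C@H](C(C)=C)[C@H]1/C=C(\C)I | intermediate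
14 | 4-methoxybenzyl alcohol | COc1ccc(CO)cc1 | starting material
15 | TES-protected E enol ether | C=C[C@]1(O[Si](CC)(CC)CC)C(C)=C[C@@H](O[Si](C(C)C)(C(C)C)C(C)C)[C@H](C(C)=C)[C@H]1/C=C(\C)OCc1ccc(OC)cc1 | intermediate
16 | (1R,4R,5S,6S)-1-ethenyl-6-[(1E)-2-(4-methoxybenzyloxy)prop-1-enyl]-2-methyl-5-(prop-1-en-2-yl)-4-(triisopropylsilyloxy)cyclohex-2-en-1-ol (key-step precursor) | C=C[C@]1(O)C(C)=C[C@@H](O[Si](C(C)C)(C(C)C)C(C)C)[C@H](C(C)=C)[C@H]1/C=C(\C)OCc1ccc(OC)cc1 | intermediate
17 | potassium alkoxide of 16 | C=C[C@]1([O-])C(C)=C[C@@H](O[Si](C(C)C)(C(C)C)C(C)C)[C@H](C(C)=C)[C@H]1/C=C(\C)OCc1ccc(OC)cc1.[K+] | intermediate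
18 | potassium (2Z)-enolate of 19 | C1/C=C([O-])/C(C)=C\[C@@H](O[Si](C(C)C)(C(C)C)C(C)C)[C@H](C(C)=C)/C=C/[C@@]1(C)OCc1ccc(OC)cc1.[K+] | intermediate
19 | (4Z,8E)-cyclodeca-4,8-dien-3-one with 10-Me/10-OPMB, 6-OTIPS, 7-isopropenyl (6R,7S,10S; key-step product) | C1[C@](C)(OCc2ccc(OC)cc2)/C=C/[C@@H](C(C)=C)[C@H](O[Si](C(C)C)(C(C)C)C(C)C)/C=C(/C)C(=O)C1 | intermediate
20 | C2=C3 trimethylsilyl enol ether of 19 | C1C=C(O[Si](C)(C)C)/C(C)=C\[C@@H](O[Si](C(C)C)(C(C)C)C(C)C)[C@H](C(C)=C)/C=C/[C@@]1(C)OCc1ccc(OC)cc1 | intermediate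
21 | (1E,4Z,8E)-trien-3-one, 10-OPMB (6R,7S,10R) | [C@@H]1(C(C)=C)/C=C/[C@@](C)(OCc2ccc(OC)cc2)/C=C/C(=O)/C(C)=C\[C@H]1O[Si](C(C)C)(C(C)C)C(C)C | intermediate
22 | (1E,4Z,8E)-10-hydroxy-trien-3-one (6R,7S,10R) | [C@@H]1(C(C)=C)/C=C/[C@@](C)(O)/C=C/C(=O)/C(C)=C\[C@H]1O[Si](C(C)C)(C(C)C)C(C)C | intermediate
23 | 8,9-epoxy-10-hydroxy-(1E,4Z)-dien-3-one (6R,7R,8S,9R,10S) | [C@@H]1(C(C)=C)[C@@H]2O[C@H]2[C@@](C)(O)/C=C/C(=O)/C(C)=C\[C@H]1O[Si](C(C)C)(C(C)C)C(C)C | intermediate
24 | 8,9-epoxy-(1E,4Z)-diene-3,10-diol (C3 epimers) | [C@@H]1(C(C)=C)[C@@H]2O[C@H]2[C@@](C)(O)/C=C/C(O)/C(C)=C\[C@H]1O[Si](C(C)C)(C(C)C)C(C)C | intermediate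
25 | (1E,4Z)-diene-3,8,10-triol (6R,7R,8R,10R; C3 epimers) | [C@@H]1(C(C)=C)[C@H](O)C[C@@](C)(O)/C=C/C(O)/C(C)=C\[C@H]1O[Si](C(C)C)(C(C)C)C(C)C | intermediate
26 | 8,10-dihydroxy-(1E,4Z)-dien-3-one (6R,7R,8R,10R) | [C@@H]1(C(C)=C)[C@H](O)C[C@@](C)(O)/C=C/C(=O)/C(C)=C\[C@H]1O[Si](C(C)C)(C(C)C)C(C)C | intermediate
27 | isobutyric anhydride | CC(C)C(=O)OC(=O)C(C)C | starting material
28 | 8-isobutyryloxy-10-hydroxy-(1E,4Z)-dien-3-one | [C@@H]1(C(C)=C)[C@H](OC(=O)C(C)C)C[C@@](C)(O)/C=C/C(=O)/C(C)=C\[C@H]1O[Si](C(C)C)(C(C)C)C(C)C | intermediate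
29 | (1R,2R)-1,2-epoxy-3-ketone, 6-OTIPS, 7-isopropenyl | [C@@H]1(C(C)=C)[C@H](OC(=O)C(C)C)C[C@@](C)(O)[C@@H]2O[C@H]2C(=O)/C(C)=C\[C@H]1O[Si](C(C)C)(C(C)C)C(C)C | intermediate
30 | 12-hydroxy derivative of 29 | [C@@H]1(C(=C)CO)[C@H](OC(=O)C(C)C)C[C@@](C)(O)[C@@H]2O[C@H]2C(=O)/C(C)=C\[C@H]1O[Si](C(C)C)(C(C)C)C(C)C | intermediate
31 | 6,12-diol | [C@@H]1(C(=C)CO)[C@H](OC(=O)C(C)C)C[C@@](C)(O)[C@@H]2O[C@H]2C(=O)/C(C)=C\[C@H]1O | intermediate
32 | 6-hydroxy-12-enal | [C@@H]1(C(=C)C=O)[C@H](OC(=O)C(C)C)C[C@@](C)(O)[C@@H]2O[C@H]2C(=O)/C(C)=C\[C@H]1O | intermediate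
33 | 6,12-lactol | C=C1C(O)O[C@@H]2/C=C(/C)C(=O)[C@@H]3O[C@H]3[C@](C)(O)C[C@@H](OC(=O)C(C)C)[C@@H]12 | intermediate
34 | CNP0273626.1 (1R,2R,6R,7R,8R,10R) | C=C1C(=O)O[C@@H]2/C=C(/C)C(=O)[C@@H]3O[C@H]3[C@](C)(O)C[C@@H](OC(=O)C(C)C)[C@@H]12 | target

## Step count and risks

Total step count: 21. Longest linear sequence: 21 steps, from 1.

**Step 10 (key step).** The [3,3] shift may be slowed because the migrating terminus is fully substituted and carries a donor oxygen. Heterolytic fragmentation of the alkoxide, a [1,3] shift to an eight-membered ring, or silyl migration to the alkoxide could then compete. The fallback sets out from 16 and comes back at 19. Charge acceleration is given up, and 16 is rearranged as the neutral alcohol in a purely thermal oxy-Cope reaction (o-dichlorobenzene, 190–210 °C, base-washed sealed tube or flow reactor). No allyl-anion character then builds up at the alkoxy-bearing carbon, and the driving force is the tautomerisation of the ten-membered dienol F1 to ketone 19.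

**Step 13.** Facial selectivity may be poor, because the E-alkene can turn through the flexible ring and offer either face to the vanadium peroxide. The fallback sets out from 22 and comes back at 28.
- If oxygen is delivered to the other face, the diastereomeric epoxide F2 is carried through the same Luche reduction (epoxy diol F3), Red-Al opening (8-epi triol F4) and MnO2 oxidation (8-epi diol F5).
- C8 is then corrected at the esterification stage. A Mitsunobu reaction of F5 with isobutyric acid (PPh3, DIAD, toluene) forms the ester with inversion and gives 28.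

**Step 18.** Three things may go wrong: poor site selectivity between the two enone double bonds, attack on the wrong face of C1=C2, or base-induced migration of the new oxirane towards the C10 alkoxide. The fallback sets out from 28 and comes back at 34. The epoxidation is moved to the last step and changed from nucleophilic to electrophilic, hydroxyl-directed delivery.
- SeO2/t-BuOOH gives the 12-hydroxy dienone F6.
- HF·pyridine gives the dienone 6,12-diol F7.
- TEMPO/PhI(OAc)2 gives the des-epoxy dienone lactone F8, in which no electron-rich alkene is left.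
- A peracid (m-CPBA, or buffered trifluoroperacetic acid) hydrogen-bonded to C10–OH then epoxidises C1=C2 on the hydroxyl-bearing face to give 34.

## Further compounds

F1 | step 10 | ten-membered C2=C3 dienol (enol of 19) | C1/C=C(O)/C(C)=C\[C@@H](O[Si](C(C)C)(C(C)C)C(C)C)[C@H](C(C)=C)/C=C/[C@@]1(C)OCc1ccc(OC)cc1
F2 | step 13 | 8,9-diastereomeric epoxide of 23 | [C@@H]1(C(C)=C)[C@H]2O[C@@H]2[C@@](C)(O)/C=C/C(=O)/C(C)=C\[C@H]1O[Si](C(C)C)(C(C)C)C(C)C
F3 | step 13 | 8,9-diastereomeric epoxy diol (C3 epimers) | [C@@H]1(C(C)=C)[C@H]2O[C@@H]2[C@@](C)(O)/C=C/C(O)/C(C)=C\[C@H]1O[Si](C(C)C)(C(C)C)C(C)C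
F4 | step 13 | 8-epi triol (C3 epimers) | [C@@H]1(C(C)=C)[C@@H](O)C[C@@](C)(O)/C=C/C(O)/C(C)=C\[C@H]1O[Si](C(C)C)(C(C)C)C(C)C
F5 | step 13 | 8-epi-8,10-dihydroxy dienone | [C@@H]1(C(C)=C)[C@@H](O)C[C@@](C)(O)/C=C/C(=O)/C(C)=C\[C@H]1O[Si](C(C)C)(C(C)C)C(C)C
F6 | step 18 | 12-hydroxy dienone, 6-OTIPS | [C@@H]1(C(=C)CO)[C@H](OC(=O)C(C)C)C[C@@](C)(O)/C=C/C(=O)/C(C)=C\[C@H]1O[Si](C(C)C)(C(C)C)C(C)C
F7 | step 18 | dienone 6,12-diol | [C@@H]1(C(=C)CO)[C@H](OC(=O)C(C)C)C[C@@](C)(O)/C=C/C(=O)/C(C)=C\[C@H]1O
F8 | step 18 | des-epoxy (1E,4Z)-dienone lactone | C=C1C(=O)O[C@@H]2/C=C(/C)C(=O)/C=C/[C@](C)(O)C[C@@H](OC(=O)C(C)C)[C@@H]12
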